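**Retrosynthetic overview**

The plan rests on the C3–C4 two-carbon unit of the pyran ring: C4 is bonded to the benzo ring (A, at C4a) and the stereogenic C3 to the quinone ring (B, at C1'), and the third carbon on C3, the C2 oxymethylene, can be installed later in the place of a boron atom.
The quinone is unmasked last from a bis-benzyl hydroquinone; before that the pyran ring, the only ring that is built, is closed at O1–C2 by Mitsunobu etherification of a phenol and a primary alcohol.
C2 is inserted by Matteson homologation and oxidation of a C3 benzylic pinacol boronate.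
That boronate is cut at C3–C1' and C4–C4a into the B-ring aryllithium, vinylboronic acid pinacol ester and the A-ring aryl triflate, joined by a palladium-catalysed enantioselective conjunctive coupling that sets C3.
The aryllithium comes from 2,3-dimethoxy-1,4-benzoquinone (reduction, benzylation, bromination) and the triflate from 2-hydroxy-4,5-dimethoxybenzaldehyde (MOM protection, Baeyer–Villiger oxidation, triflation); both arenes are bought, so the ring order is pyran ring (step 11), then quinone oxidation level (step 12).

Key step: step 7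

Assumption: the target SMILES defines C3 as (S); the (Rp,Rp) antipode of MandyPhos in step 7 is taken, by analogy with simple aryl/aryl cases, to give the (S)-boronate, and the mirror-image ligand (also commercial) is used if the first run shows the opposite sense.

**Route**

Step 1
Reactants: 1 2,3-dimethoxy-1,4-benzoquinone
Product: 2 2,3-dimethoxybenzene-1,4-diol
Conditions: Na2S2O4, EtOAc/H2O, rt, under N2
Reagents that add atoms: none
Why: Dithionite reduces the quinone to the hydroquinone by two-electron transfer (quinone reduction), and nothing else in the molecule is reducible.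

Step 2
Reactants: 2 2,3-dimethoxybenzene-1,4-diol; 3 benzyl bromide
Product: 4 1,4-bis(benzyloxy)-2,3-dimethoxybenzene
Conditions: BnBr (2.3 equiv), K2CO3, degassed DMF, 60 °C
Reagents that add atoms: benzyl bromide (compound 3), BrCc1ccccc1
Why: Double Williamson etherification (SN2 of the phenoxides on benzyl bromide) under oxygen-free conditions should cap both hydroxyls as hydrogenolysable ethers that keep the quinone oxidation level latent through the organolithium and palladium steps.

Step 3
Reactants: 4 1,4-bis(benzyloxy)-2,3-dimethoxybenzene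
Product: 5 1,4-bis(benzyloxy)-5-bromo-2,3-dimethoxybenzene
Conditions: NBS (1.0 equiv), MeCN, 0 °C → rt
Reagents that add atoms: N-bromosuccinimide, BrN1C(=O)CCC1=O
Why: Electrophilic aromatic bromination by NBS should occur on the tetra-oxygenated ring, whose two free positions are equivalent, so one equivalent should give a single monobromide while the unactivated benzyl rings stay untouched.

Step 4
Reactants: 6 2-hydroxy-4,5-dimethoxybenzaldehyde
Product: 7 4,5-dimethoxy-2-(methoxymethoxy)benzaldehyde
Conditions: MOMCl, i-Pr2NEt, CH2Cl2, 0 °C → rt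
Reagents that add atoms: chloromethyl methyl ether, COCCl
Why: O-Alkylation of the phenol with MOMCl under amine base (acetal protection) should give an ether that withstands peracid, base, organolithium and Pd(0) and can be removed later without touching benzyl ethers.

Step 5
Reactants: 7 4,5-dimethoxy-2-(methoxymethoxy)benzaldehyde
Product: 9 4,5-dimethoxy-2-(methoxymethoxy)phenol, via aryl formate 8 (not isolated)
Conditions: mCPBA, CH2Cl2, 0 °C → rt; then K2CO3 (cat.), MeOH, rt
Reagents that add atoms: meta-chloroperoxybenzoic acid, OOC(=O)c1cccc(Cl)c1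
Why: Baeyer–Villiger oxidation of the electron-rich benzaldehyde (Dakin-type, aryl migration favoured by the ortho and para oxygen donors) should give the aryl formate, which mild methanolysis cleaves to the phenol.

Step 6
Reactants: 9 4,5-dimethoxy-2-(methoxymethoxy)phenol
Product: 10 4,5-dimethoxy-2-(methoxymethoxy)phenyl trifluoromethanesulfonate
Conditions: PhNTf2, Et3N, DMAP (cat.), CH2Cl2, 0 °C → rt
Reagents that add atoms: N-phenylbis(trifluoromethanesulfonimide), O=S(=O)(N(c1ccccc1)S(=O)(=O)C(F)(F)F)C(F)(F)F
Why: O-Sulfonylation of the phenoxide with the mild triflyl donor PhNTf2 should give the aryl triflate without generating acid that could cleave the neighbouring MOM acetal.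

Step 7
Reactants: 5 1,4-bis(benzyloxy)-5-bromo-2,3-dimethoxybenzene; 11 vinylboronic acid pinacol ester; 10 4,5-dimethoxy-2-(methoxymethoxy)phenyl trifluoromethanesulfonate
Product: 14 2-{(1S)-1-[2,5-bis(benzyloxy)-3,4-dimethoxyphenyl]-2-[4,5-dimethoxy-2-(methoxymethoxy)phenyl]ethyl}-4,4,5,5-tetramethyl-1,3,2-dioxaborolane, via aryllithium 12 (not isolated), via lithium vinylboronate complex 13 (not isolated)
Conditions: n-BuLi (1.0 equiv), THF, −78 °C; 11, −78 °C → rt; THF and n-BuBr removed in vacuo; then 10 (1.1 equiv), Pd(OAc)2 (2 mol%), (Rp,Rp)-MandyPhos (2.4 mol%), THF, 60 °C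
Reagents that add atoms: none
Why: Bromine–lithium exchange gives the aryllithium, which adds to boron to form the four-coordinate alkenyl ate complex; the cationic arylpalladium(II) species from oxidative addition of the triflate binds the vinyl π-bond and triggers a 1,2-metallate shift in which the B-ring aryl group moves from boron to the α-carbon (C3–C1') anti to palladium while the β-carbon bonds to palladium, and reductive elimination then forms C4–C4a. The closest known reaction type is the palladium/MandyPhos-catalysed enantioselective conjunctive cross-coupling of vinylboron ate complexes with aryl triflates, which is established for aryl migrating groups. No ring is closed in this step. The one new stereocentre, C3, is set by the chiral bisphosphine, which decides which enantiotopic face of the bound alkenyl ate complex palladium occupies as the aryl group migrates; the substrates carry no stereocentre that could interfere. The step needs the metallate shift to outrun direct aryl or vinyl transfer to palladium (Suzuki coupling) and β-hydride elimination: the non-coordinating triflate keeps palladium cationic and π-acidic, the electron-rich aryl group migrates readily, the chelating wide-bite-angle ligand leaves no free site for β-hydride loss, and inhibiting bromide is carried off as 1-bromobutane before the catalyst is added. Regiochemistry is fixed by the mechanism, since the migrating group can only reach the boron-bearing carbon.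

Step 8
Reactants: 14 2-{(1S)-1-[2,5-bis(benzyloxy)-3,4-dimethoxyphenyl]-2-[4,5-dimethoxy-2-(methoxymethoxy)phenyl]ethyl}-4,4,5,5-tetramethyl-1,3,2-dioxaborolane
Product: 16 2-{(2S)-2-[2,5-bis(benzyloxy)-3,4-dimethoxyphenyl]-3-[4,5-dimethoxy-2-(methoxymethoxy)phenyl]propyl}-4,4,5,5-tetramethyl-1,3,2-dioxaborolane, via chloromethyl boronate complex 15 (not isolated)
Conditions: BrCH2Cl (2 equiv), n-BuLi (1.8 equiv), THF, −78 °C → rt
Reagents that add atoms: bromochloromethane, ClCBr
Why: Matteson homologation: chloromethyllithium generated in situ adds to boron and the secondary benzylic carbon shifts onto the CH2Cl carbon with loss of chloride and retention at C3, so C2 should be inserted without touching the stereocentre.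

Step 9
Reactants: 16 2-{(2S)-2-[2,5-bis(benzyloxy)-3,4-dimethoxyphenyl]-3-[4,5-dimethoxy-2-(methoxymethoxy)phenyl]propyl}-4,4,5,5-tetramethyl-1,3,2-dioxaborolane
Product: 17 (2S)-2-[2,5-bis(benzyloxy)-3,4-dimethoxyphenyl]-3-[4,5-dimethoxy-2-(methoxymethoxy)phenyl]propan-1-ol
Conditions: 30% H2O2, 3 M NaOH, THF, 0 °C → rt
Reagents that add atoms: hydrogen peroxide, OO
Why: Boron oxidation with basic hydrogen peroxide (hydroperoxide addition to boron, then 1,2-shift of the primary alkyl group to oxygen) should give the primary alcohol; C3 is not a reacting centre and the aryl ethers are inert.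

Step 10
Reactants: 17 (2S)-2-[2,5-bis(benzyloxy)-3,4-dimethoxyphenyl]-3-[4,5-dimethoxy-2-(methoxymethoxy)phenyl]propan-1-ol
Product: 18 2-{(2S)-2-[2,5-bis(benzyloxy)-3,4-dimethoxyphenyl]-3-hydroxypropyl}-4,5-dimethoxyphenol
Conditions: HCl (aq, 3 M), MeOH/THF, 40 °C
Reagents that add atoms: none
Why: Acid-catalysed acetal methanolysis should remove the MOM group as dimethoxymethane, while benzyl and methyl aryl ethers and the primary alcohol are stable to dilute methanolic HCl.

Step 11
Reactants: 18 2-{(2S)-2-[2,5-bis(benzyloxy)-3,4-dimethoxyphenyl]-3-hydroxypropyl}-4,5-dimethoxyphenol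
Product: 19 (3S)-3-[2,5-bis(benzyloxy)-3,4-dimethoxyphenyl]-6,7-dimethoxychromane
Conditions: PPh3, DIAD, THF, 0 °C → rt
Reagents that add atoms: none
Why: Intramolecular Mitsunobu etherification: the primary alcohol is activated as its alkoxyphosphonium ion and displaced by the phenoxide in a 6-exo-tet closure that forms O1–C2 and the pyran ring, with C3 untouched because it is not the electrophilic carbon.

Step 12
Reactants: 19 (3S)-3-[2,5-bis(benzyloxy)-3,4-dimethoxyphenyl]-6,7-dimethoxychromane
Product: 21 5-[(3S)-6,7-dimethoxychroman-3-yl]-2,3-dimethoxy-1,4-benzoquinone (the target), via hydroquinone 20 (not isolated)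
Conditions: H2 (1 atm), 10% Pd/C, EtOAc, rt; filtered under Ar; then Ag2O, Na2SO4, Et2O, rt
Reagents that add atoms: none
Why: Hydrogenolysis of the two aryl benzyl ethers over Pd/C should release the hydroquinone, which neutral silver(I) oxide dehydrogenates to the para-quinone (hydroquinone oxidation); neither operation is basic, so the C3–H next to the quinone should not enolise.

**Compound list**

1 | 2,3-dimethoxy-1,4-benzoquinone | COC1=C(OC)C(=O)C=CC1=O | starting material
2 | 2,3-dimethoxybenzene-1,4-diol | COc1c(O)ccc(O)c1OC | intermediate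
3 | benzyl bromide | BrCc1ccccc1 | starting material
4 | 1,4-bis(benzyloxy)-2,3-dimethoxybenzene | COc1c(OCc2ccccc2)ccc(OCc2ccccc2)c1OC | intermediate
5 | 1,4-bis(benzyloxy)-5-bromo-2,3-dimethoxybenzene | COc1c(OCc2ccccc2)cc(Br)c(OCc2ccccc2)c1OC | intermediate
6 | 2-hydroxy-4,5-dimethoxybenzaldehyde | COc1cc(O)c(C=O)cc1OC | starting material
7 | 4,5-dimethoxy-2-(methoxymethoxy)benzaldehyde | COCOc1cc(OC)c(OC)cc1C=O | intermediate
8 | 4,5-dimethoxy-2-(methoxymethoxy)phenyl formate | COCOc1cc(OC)c(OC)cc1OC=O | intermediate (not isolated)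
9 | 4,5-dimethoxy-2-(methoxymethoxy)phenol | COCOc1cc(OC)c(OC)cc1O | intermediate
10 | 4,5-dimethoxy-2-(methoxymethoxy)phenyl trifluoromethanesulfonate | COCOc1cc(OC)c(OC)cc1OS(=O)(=O)C(F)(F)F | intermediate
11 | vinylboronic acid pinacol ester (4,4,5,5-tetramethyl-2-vinyl-1,3,2-dioxaborolane) | C=CB1OC(C)(C)C(C)(C)O1 | starting material
12 | [2,5-bis(benzyloxy)-3,4-dimethoxyphenyl]lithium | [Li]c1cc(OCc2ccccc2)c(OC)c(OC)c1OCc1ccccc1 | intermediate (not isolated)
13 | lithium [2,5-bis(benzyloxy)-3,4-dimethoxyphenyl](ethenyl)(pinacolato)borate | [Li+].C=C[B-]1(c2cc(OCc3ccccc3)c(OC)c(OC)c2OCc2ccccc2)OC(C)(C)C(C)(C)O1 | intermediate (not isolated)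
14 | 2-{(1S)-1-[2,5-bis(benzyloxy)-3,4-dimethoxyphenyl]-2-[4,5-dimethoxy-2-(methoxymethoxy)phenyl]ethyl}-4,4,5,5-tetramethyl-1,3,2-dioxaborolane | COc1c(OCc2ccccc2)cc([C@H](Cc2cc(OC)c(OC)cc2OCOC)B2OC(C)(C)C(C)(C)O2)c(OCc2ccccc2)c1OC | intermediate
15 | lithium (chloromethyl) ate complex of boronate 14 (C3 configuration as in 14) | [Li+].COc1c(OCc2ccccc2)cc([C@H](Cc2cc(OC)c(OC)cc2OCOC)[B-]2(CCl)OC(C)(C)C(C)(C)O2)c(OCc2ccccc2)c1OC | intermediate (not isolated)
16 | 2-{(2S)-2-[2,5-bis(benzyloxy)-3,4-dimethoxyphenyl]-3-[4,5-dimethoxy-2-(methoxymethoxy)phenyl]propyl}-4,4,5,5-tetramethyl-1,3,2-dioxaborolane | COc1c(OCc2ccccc2)cc([C@H](Cc2cc(OC)c(OC)cc2OCOC)CB2OC(C)(C)C(C)(C)O2)c(OCc2ccccc2)c1OC | intermediate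
17 | (2S)-2-[2,5-bis(benzyloxy)-3,4-dimethoxyphenyl]-3-[4,5-dimethoxy-2-(methoxymethoxy)phenyl]propan-1-ol | COc1c(OCc2ccccc2)cc([C@H](Cc2cc(OC)c(OC)cc2OCOC)CO)c(OCc2ccccc2)c1OC | intermediate
18 | 2-{(2S)-2-[2,5-bis(benzyloxy)-3,4-dimethoxyphenyl]-3-hydroxypropyl}-4,5-dimethoxyphenol | COc1c(OCc2ccccc2)cc([C@H](Cc2cc(OC)c(OC)cc2O)CO)c(OCc2ccccc2)c1OC | intermediate
19 | (3S)-3-[2,5-bis(benzyloxy)-3,4-dimethoxyphenyl]-6,7-dimethoxychromane | COc1c(OCc2ccccc2)cc([C@H]2COc3cc(OC)c(OC)cc3C2)c(OCc2ccccc2)c1OC | intermediate
20 | 5-[(3S)-6,7-dimethoxychroman-3-yl]-2,3-dimethoxybenzene-1,4-diol | COc1c(O)cc([C@H]2COc3cc(OC)c(OC)cc3C2)c(O)c1OC | intermediate (not isolated)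
21 | 5-[(3S)-6,7-dimethoxychroman-3-yl]-2,3-dimethoxy-1,4-benzoquinone (the target) | COC1=C(OC)C(=O)C([C@H]2COc3cc(OC)c(OC)cc3C2)=CC1=O | target

**Step count**

Total: 12 steps. Longest linear sequence: 9 steps (steps 1–3 or 4–6, then 7–12).

**Steps most likely to fail**

Step 7. The aryl group on boron may be handed directly to palladium (biaryl by Suzuki transfer) instead of migrating to carbon. Oxidative addition of the electron-rich ortho-alkoxy triflate may be slow, traces of bromide may stall the cationic catalyst, and facial discrimination may be poor with an ortho-benzyloxy migrating group. The fallback sets out from bromide 5 and aldehyde 7, comes back at alcohol 17, and replaces steps 7–9 with an asymmetric hydrogenation: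
- Palladium-catalysed Negishi coupling of 5 with the Reformatsky reagent of ethyl bromoacetate (Pd2(dba)3, Q-Phos, THF) should give ethyl [2,5-bis(benzyloxy)-3,4-dimethoxyphenyl]acetate F1.
- Saponification with LiOH should give [2,5-bis(benzyloxy)-3,4-dimethoxyphenyl]acetic acid F2.
- Perkin condensation of this acid with 7 (Ac2O, Et3N, 100 °C) should give (2E)-2-[2,5-bis(benzyloxy)-3,4-dimethoxyphenyl]-3-[4,5-dimethoxy-2-(methoxymethoxy)phenyl]prop-2-enoic acid F3.
- Carboxyl-directed asymmetric hydrogenation of this α-aryl cinnamic acid with a chiral spiro phosphine–oxazoline iridium catalyst (H2, Et3N, MeOH), a homogeneous catalyst that leaves benzyl ethers intact, should set C3 and give (2S)-2-[2,5-bis(benzyloxy)-3,4-dimethoxyphenyl]-3-[4,5-dimethoxy-2-(methoxymethoxy)phenyl]propanoic acid F4.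
- LiAlH4 reduction in THF should then deliver 17.

Step 8. The short-lived carbenoid may decompose before it adds to the hindered benzylic boron, or it may insert a second time into the less hindered primary boronate that forms. The fallback sets out from boronate 14, comes back at alcohol 17, and replaces steps 8 and 9:
- Zweifel olefination of 14 with vinyllithium (thermally stable, so it can be used in excess), then I2 and NaOMe in THF/MeOH, should give by a stereoretentive 1,2-shift and anti elimination (3R)-3-[2,5-bis(benzyloxy)-3,4-dimethoxyphenyl]-4-[4,5-dimethoxy-2-(methoxymethoxy)phenyl]but-1-ene F5.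
- Lemieux–Johnson cleavage (OsO4 cat., NaIO4, 2,6-lutidine, dioxane/H2O) should give (2S)-2-[2,5-bis(benzyloxy)-3,4-dimethoxyphenyl]-3-[4,5-dimethoxy-2-(methoxymethoxy)phenyl]propanal F6.
- This aldehyde is reduced at once with NaBH4 at 0 °C, before the α-aryl aldehyde can enolise, to give 17.

Step 12. Cleavage of the two flanked benzyl ethers on the metal surface may be slow or incomplete, partial oxidation may leave quinhydrone-type mixtures, and enolisation of C3–H towards a quinone methide would erode the stereocentre. The fallback sets out from chromane 19 and comes back at hydroquinone 20. The benzyl groups are removed without hydrogen or a metal surface by BCl3 with pentamethylbenzene as cation scavenger in CH2Cl2 at −78 °C, where aryl methyl ethers and the chroman ether should persist. The hydroquinone 20 obtained is then oxidised to 21 as in the second half of step 12.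

**Further compounds**

F1 | step 7 | ethyl [2,5-bis(benzyloxy)-3,4-dimethoxyphenyl]acetate | CCOC(=O)Cc1cc(OCc2ccccc2)c(OC)c(OC)c1OCc1ccccc1
F2 | step 7 | [2,5-bis(benzyloxy)-3,4-dimethoxyphenyl]acetic acid | OC(=O)Cc1cc(OCc2ccccc2)c(OC)c(OC)c1OCc1ccccc1
F3 | step 7 | (2E)-2-[2,5-bis(benzyloxy)-3,4-dimethoxyphenyl]-3-[4,5-dimethoxy-2-(methoxymethoxy)phenyl]prop-2-enoic acid | OC(=O)/C(=C/c1cc(OC)c(OC)cc1OCOC)c1cc(OCc2ccccc2)c(OC)c(OC)c1OCc1ccccc1
F4 | step 7 | (2S)-2-[2,5-bis(benzyloxy)-3,4-dimethoxyphenyl]-3-[4,5-dimethoxy-2-(methoxymethoxy)phenyl]propanoic acid | COc1c(OCc2ccccc2)cc([C@H](Cc2cc(OC)c(OC)cc2OCOC)C(=O)O)c(OCc2ccccc2)c1OC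
F5 | step 8 | (3R)-3-[2,5-bis(benzyloxy)-3,4-dimethoxyphenyl]-4-[4,5-dimethoxy-2-(methoxymethoxy)phenyl]but-1-ene | COc1c(OCc2ccccc2)cc([C@H](Cc2cc(OC)c(OC)cc2OCOC)C=C)c(OCc2ccccc2)c1OC
F6 | step 8 | (2S)-2-[2,5-bis(benzyloxy)-3,4-dimethoxyphenyl]-3-[4,5-dimethoxy-2-(methoxymethoxy)phenyl]propanal | COc1c(OCc2ccccc2)cc([C@H](Cc2cc(OC)c(OC)cc2OCOC)C=O)c(OCc2ccccc2)c1OC
F0 | step 12 | none | none
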